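**Plan**

- Cuts, in retrosynthetic order: the prenyl C=C (cross-metathesis of a 5'-allyl group), the three O–benzyl bonds, C4–C4a of ring C, O1–C2, and C3–C1' (an aryl shift away from an aldehyde carbon). This leaves ring A as 3,5-bis(benzyloxy)phenol and ring B as 3,5-dimethoxyphenol.
- Enabling feature: ring A is a symmetrical 3,5-dioxygenated phenol. Its two carbons ortho to O1 (either one becomes C4a) are equivalent, and each lies ortho to one and para to the other benzyloxy oxygen (future O5 and O7). The C4 acyl carbon can therefore be attached last and in only one way.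
- Forward order: ring B receives an allyl group between its two OMe groups, a CHO next to the phenol and an O-benzyl group, and is then homologated to a 2-aryl-3-hydroxyacrylate. That is joined to ring A through O1–C2 as an aryl vinyl ether. Ring C, the only ring built, is closed by Friedel–Crafts acylation.
- Stereochemistry: the target has no stereocentre. The only element to control is the Z geometry of acid 14, which comes from chelation-controlled enol tosylation followed by retentive vinylic substitution.
- The side chain stays allyl through the three acidic operations (steps 6, 10 and 11) and becomes prenyl in the last step.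

Key step: step 10

Remark on the chemistry: ring B is numbered 2'-OH, 4'-OMe, 5'-prenyl, 6'-OMe. Compound 10 is drawn as its hydrogen-bonded Z enol; it equilibrates with the formyl tautomer, which does not matter because step 7 passes through the common enolate.

**Route**

Step 1
Reactants: 1 3,5-dimethoxyphenol
Product: 2 (3,5-dimethoxyphenoxy)triisopropylsilane
Conditions: TIPSCl, imidazole, DMF, rt
Reagents that add atoms: chlorotriisopropylsilane CC(C)[Si](Cl)(C(C)C)C(C)C
Why: Imidazole-promoted silylation of a phenol, giving a bulky and weakly coordinating OTIPS group that neither directs nor allows metalation at its flanks in step 2.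

Step 2
Reactants: 2 (3,5-dimethoxyphenoxy)triisopropylsilane; 3 allyl bromide
Product: 5 (4-allyl-3,5-dimethoxyphenoxy)triisopropylsilane, via aryllithium 4 (not isolated)
Conditions: n-BuLi, THF, 0 °C to rt; then 3, −78 °C to rt
Reagents that add atoms: none
Why: Directed ortho-metalation, in which the C–H between the two methoxy groups is acidified and chelated by both while the positions beside OTIPS are shielded, and the aryllithium then displaces bromide from 3 by SN2 alkylation.

Step 3
Reactants: 5 (4-allyl-3,5-dimethoxyphenoxy)triisopropylsilane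
Product: 6 4-allyl-3,5-dimethoxyphenol
Conditions: TBAF, AcOH, THF, 0 °C
Reagents that add atoms: none
Why: Fluoride-induced cleavage of an aryl silyl ether, buffered with acetic acid, should release a symmetrical phenol whose two remaining ring C–H positions are equivalent.

Step 4
Reactants: 6 4-allyl-3,5-dimethoxyphenol
Product: 7 3-allyl-6-hydroxy-2,4-dimethoxybenzaldehyde
Conditions: MgCl2, Et3N, (CH2O)n, MeCN, reflux; then 1 M HCl
Reagents that add atoms: paraformaldehyde (as formaldehyde) C=O
Why: Casnati–Skattebøl ortho-formylation, in which the magnesium phenoxide delivers formaldehyde to the ortho carbon through a chelate, a second formaldehyde oxidises the benzylic alkoxide by hydride transfer, and the symmetry of 6 allows only one product.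

Step 5
Reactants: 7 3-allyl-6-hydroxy-2,4-dimethoxybenzaldehyde
Product: 8 3-allyl-6-(benzyloxy)-2,4-dimethoxybenzaldehyde
Conditions: BnBr, K2CO3, DMF, 50 °C
Reagents that add atoms: benzyl bromide BrCc1ccccc1
Why: Williamson etherification caps the future 2'-OH with a group that withstands base and mild acid and keeps this oxygen from lactonising onto the acyl carbon later.

Step 6
Reactants: 8 3-allyl-6-(benzyloxy)-2,4-dimethoxybenzaldehyde; 9 ethyl diazoacetate
Product: 10 ethyl (Z)-2-[3-allyl-6-(benzyloxy)-2,4-dimethoxyphenyl]-3-hydroxyacrylate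
Conditions: HBF4·OEt2 (10–20 mol %), CH2Cl2, −78 °C to rt
Reagents that add atoms: none
Why: Acid-catalysed addition of the diazo ester to the aldehyde, then loss of N2 with a 1,2-aryl shift (the aryl-migration variant of the Roskamp homologation), where the trioxygenated ring is an excellent migrating group and should outrun the hydride shift that gives a β-keto ester.

Step 7
Reactants: 10 ethyl (Z)-2-[3-allyl-6-(benzyloxy)-2,4-dimethoxyphenyl]-3-hydroxyacrylate
Product: 11 ethyl (Z)-2-[3-allyl-6-(benzyloxy)-2,4-dimethoxyphenyl]-3-(tosyloxy)acrylate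
Conditions: TsCl, N-methylimidazole, LiOH, CH2Cl2, 0 °C
Reagents that add atoms: 4-toluenesulfonyl chloride Cc1ccc(S(=O)(=O)Cl)cc1
Why: Stereoselective enol tosylation of an α-formyl ester, in which lithium chelates the enolate oxygen and the ester carbonyl so the tosylimidazolium reagent traps the oxygen cis to the ester (Z).

Step 8
Reactants: 11 ethyl (Z)-2-[3-allyl-6-(benzyloxy)-2,4-dimethoxyphenyl]-3-(tosyloxy)acrylate; 12 3,5-bis(benzyloxy)phenol
Product: 13 ethyl (Z)-2-[3-allyl-6-(benzyloxy)-2,4-dimethoxyphenyl]-3-[3,5-bis(benzyloxy)phenoxy]acrylate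
Conditions: Cs2CO3, MeCN, 0 °C to rt
Reagents that add atoms: none
Why: Nucleophilic vinylic substitution by addition–elimination, in which the phenoxide oxygen adds to the acrylate β-carbon and the very good leaving group departs before the C–C bond rotates far, so O1–C2 should form with mainly retained Z geometry and without the acid-promoted C-alkylation of ring A that leads to 3-arylcoumarins.

Step 9
Reactants: 13 ethyl (Z)-2-[3-allyl-6-(benzyloxy)-2,4-dimethoxyphenyl]-3-[3,5-bis(benzyloxy)phenoxy]acrylate
Product: 14 (Z)-2-[3-allyl-6-(benzyloxy)-2,4-dimethoxyphenyl]-3-[3,5-bis(benzyloxy)phenoxy]acrylic acid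
Conditions: LiOH, THF/H2O, 40 °C; then 1 M HCl to pH 3, 0 °C
Reagents that add atoms: lithium hydroxide [Li+].[OH-]
Why: Saponification, as practised on 3-aryloxy- and 3-alkoxyacrylates, run without an alcohol cosolvent so that no alkoxide can exchange with the aryloxy group at the β-carbon.

Step 10
Reactants: 14 (Z)-2-[3-allyl-6-(benzyloxy)-2,4-dimethoxyphenyl]-3-[3,5-bis(benzyloxy)phenoxy]acrylic acid
Product: 16 3-[3-allyl-6-(benzyloxy)-2,4-dimethoxyphenyl]-5,7-bis(benzyloxy)-4H-chromen-4-one, via mixed trifluoroacetic anhydride 15 (not isolated)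
Conditions: (CF3CO)2O (1.3 equiv), CH2Cl2 (0.02 M), 0 °C to rt
Reagents that add atoms: none
Why: Trifluoroacetic anhydride turns acid 14 into mixed anhydride 15, which reacts as (or ionises to) an acylium ion stabilised by the C2 oxygen, and the ring A carbon ortho to O1 attacks it and loses its proton to rearomatise, which makes the C4–C4a bond. The closest known reaction type is the cyclodehydration of 3-aryloxyacrylic acids to chromones by intramolecular Friedel–Crafts acylation. Ring C closes as a six-membered ring by electrophilic aromatic substitution, 6-exo-trig at the anhydride carbonyl, and no stereocentre is formed. Three selectivities are needed: chromone rather than coumarin connectivity is locked by the O1–C2 bond from step 8, the site on ring A is unambiguous because its two carbons ortho to O1 are equivalent by symmetry and each is ortho to one and para to the other benzyloxy group, and transfer of the substrate acyl group rather than trifluoroacetyl is favoured by intramolecularity, dilution and only a small excess of anhydride. The Z geometry holds the acyl carbon next to ring A, and any E isomer should drain through the Z form because the push–pull alkene isomerises by reversible protonation at C3 in the trifluoroacetic acid that is released. The allyl group and the benzyl and methyl ethers should be inert to two equivalents of dilute trifluoroacetic acid at this temperature.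

Step 11
Reactants: 16 3-[3-allyl-6-(benzyloxy)-2,4-dimethoxyphenyl]-5,7-bis(benzyloxy)-4H-chromen-4-one
Product: 17 3-(3-allyl-6-hydroxy-2,4-dimethoxyphenyl)-5,7-dihydroxy-4H-chromen-4-one
Conditions: BCl3, pentamethylbenzene, CH2Cl2, −78 °C; quench MeOH/CHCl3, then water
Reagents that add atoms: none
Why: Lewis-acid debenzylation with a non-Lewis-basic cation scavenger, in which BCl3 ionises the three O–benzyl bonds, pentamethylbenzene traps the benzyl cations, the methyl ethers hold at −78 °C, and the monosubstituted allyl alkene is far less easily protonated by the HCl released than a prenyl group would be.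

Step 12
Reactants: 17 3-(3-allyl-6-hydroxy-2,4-dimethoxyphenyl)-5,7-dihydroxy-4H-chromen-4-one; 18 2-methylbut-2-ene
Product: 19 5,7-dihydroxy-3-[6-hydroxy-2,4-dimethoxy-3-(3-methylbut-2-en-1-yl)phenyl]-4H-chromen-4-one (target)
Conditions: second-generation Grubbs catalyst RuCl2(=CHPh)(PCy3)(H2IMes) (5 mol %), 18/CH2Cl2 1:1, 40 °C, sealed tube
Reagents that add atoms: none
Why: Olefin cross-metathesis of a terminal allyl arene with excess 2-methylbut-2-ene, the standard allyl-to-prenyl conversion, which tolerates free phenols and leaves the electron-poor trisubstituted C2=C3 bond of the chromone untouched.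

**Compound list**

1 | 3,5-dimethoxyphenol | COc1cc(O)cc(OC)c1 | starting material
2 | (3,5-dimethoxyphenoxy)triisopropylsilane | COc1cc(OC)cc(O[Si](C(C)C)(C(C)C)C(C)C)c1 | intermediate
3 | allyl bromide | C=CCBr | starting material
4 | 2,6-dimethoxy-4-(triisopropylsilyloxy)phenyllithium | [Li]c1c(OC)cc(O[Si](C(C)C)(C(C)C)C(C)C)cc1OC | intermediate
5 | (4-allyl-3,5-dimethoxyphenoxy)triisopropylsilane | C=CCc1c(OC)cc(O[Si](C(C)C)(C(C)C)C(C)C)cc1OC | intermediate
6 | 4-allyl-3,5-dimethoxyphenol | C=CCc1c(OC)cc(O)cc1OC | intermediate
7 | 3-allyl-6-hydroxy-2,4-dimethoxybenzaldehyde | O=Cc1c(O)cc(OC)c(CC=C)c1OC | intermediate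
8 | 3-allyl-6-(benzyloxy)-2,4-dimethoxybenzaldehyde | O=Cc1c(OCc2ccccc2)cc(OC)c(CC=C)c1OC | intermediate
9 | ethyl diazoacetate | CCOC(=O)C=[N+]=[N-] | starting material
10 | ethyl (Z)-2-[3-allyl-6-(benzyloxy)-2,4-dimethoxyphenyl]-3-hydroxyacrylate | CCOC(=O)/C(=C\O)c1c(OCc2ccccc2)cc(OC)c(CC=C)c1OC | intermediate
11 | ethyl (Z)-2-[3-allyl-6-(benzyloxy)-2,4-dimethoxyphenyl]-3-(tosyloxy)acrylate | CCOC(=O)/C(=C\OS(=O)(=O)c1ccc(C)cc1)c1c(OCc2ccccc2)cc(OC)c(CC=C)c1OC | intermediate
12 | 3,5-bis(benzyloxy)phenol | Oc1cc(OCc2ccccc2)cc(OCc2ccccc2)c1 | starting material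
13 | ethyl (Z)-2-[3-allyl-6-(benzyloxy)-2,4-dimethoxyphenyl]-3-[3,5-bis(benzyloxy)phenoxy]acrylate | CCOC(=O)/C(=C\Oc1cc(OCc2ccccc2)cc(OCc2ccccc2)c1)c1c(OCc2ccccc2)cc(OC)c(CC=C)c1OC | intermediate
14 | (Z)-2-[3-allyl-6-(benzyloxy)-2,4-dimethoxyphenyl]-3-[3,5-bis(benzyloxy)phenoxy]acrylic acid | OC(=O)/C(=C\Oc1cc(OCc2ccccc2)cc(OCc2ccccc2)c1)c1c(OCc2ccccc2)cc(OC)c(CC=C)c1OC | intermediate
15 | mixed anhydride of 14 with trifluoroacetic acid | O=C(OC(=O)C(F)(F)F)/C(=C\Oc1cc(OCc2ccccc2)cc(OCc2ccccc2)c1)c1c(OCc2ccccc2)cc(OC)c(CC=C)c1OC | intermediate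
16 | 3-[3-allyl-6-(benzyloxy)-2,4-dimethoxyphenyl]-5,7-bis(benzyloxy)-4H-chromen-4-one | O=c1c(-c2c(OCc3ccccc3)cc(OC)c(CC=C)c2OC)coc2cc(OCc3ccccc3)cc(OCc3ccccc3)c12 | intermediate
17 | 3-(3-allyl-6-hydroxy-2,4-dimethoxyphenyl)-5,7-dihydroxy-4H-chromen-4-one | O=c1c(-c2c(O)cc(OC)c(CC=C)c2OC)coc2cc(O)cc(O)c12 | intermediate
18 | 2-methylbut-2-ene | CC=C(C)C | starting material
19 | 5,7-dihydroxy-3-[6-hydroxy-2,4-dimethoxy-3-(3-methylbut-2-en-1-yl)phenyl]-4H-chromen-4-one | COc1cc(O)c(-c2coc3cc(O)cc(O)c3c2=O)c(OC)c1CC=C(C)C | target

**Step count**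

Total steps: 12. Longest linear sequence: 12 (1 to 19). Ring A phenol 12 is bought and enters at step 8.

**Steps most likely to fail**

Step 6. The doubly ortho-substituted, strongly donor-stabilised aldehyde may add the diazo ester too slowly. Hydride shift may then compete with aryl shift, and the acid may consume the diazo ester. The fallback sets out from 8 and builds the same carbon chain one carbon at a time.
- Wittig olefination with (methoxymethyl)triphenylphosphonium chloride and KOtBu in THF should give the enol ether 3-allyl-6-(benzyloxy)-2,4-dimethoxy-1-(2-methoxyvinyl)benzene F1.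
- Hydrolysis with 2 M HCl in THF should give the arylacetaldehyde F2.
- Pinnick oxidation (NaClO2, NaH2PO4, excess 2-methylbut-2-ene, t-BuOH/H2O) should give the arylacetic acid F3.
- Alkylation with EtI and K2CO3 in DMF should give the ethyl arylacetate F4.
- A crossed Claisen condensation with ethyl formate and NaH in THF comes back to the route at 10.

Step 8. The hard phenoxide may attack sulfur instead of carbon, which transfers the sulfonyl group and returns the enolate. The alkene geometry may also erode during addition–elimination.

Step 10. Isomerisation of E to Z material may be too slow. The activated acyl group may be captured by the neighbouring 2'-benzyloxy oxygen with loss of the benzyl group. The free positions of rings A and B may be trifluoroacetylated. The fallback reverses the order of the two ring C bonds and sets out from 10.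
- Warming with aqueous LiOH in THF removes the formyl group by retro-Claisen cleavage and saponifies the ester, giving the arylacetic acid F3 (the same acid as in the first fallback).
- Intermolecular acylation of commercial 1,3,5-tris(benzyloxy)benzene with this acid and trifluoroacetic anhydride in CH2Cl2 should give the tris(benzyloxy) deoxybenzoin F5.
- One equivalent of BCl3 at −78 °C removes a single benzyl group ortho to the ketone under chelation control, giving the 2-hydroxy deoxybenzoin F6.
- Heating with N,N-dimethylformamide dimethyl acetal in toluene inserts C2 and closes O1–C2, which comes back to the route at 16.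

**Further compounds**

F1 | step 6 | 3-allyl-6-(benzyloxy)-2,4-dimethoxy-1-(2-methoxyvinyl)benzene (E/Z mixture) | COC=Cc1c(OCc2ccccc2)cc(OC)c(CC=C)c1OC
F2 | step 6 | 2-[3-allyl-6-(benzyloxy)-2,4-dimethoxyphenyl]acetaldehyde | O=CCc1c(OCc2ccccc2)cc(OC)c(CC=C)c1OC
F3 | step 6 | 2-[3-allyl-6-(benzyloxy)-2,4-dimethoxyphenyl]acetic acid | OC(=O)Cc1c(OCc2ccccc2)cc(OC)c(CC=C)c1OC
F4 | step 6 | ethyl 2-[3-allyl-6-(benzyloxy)-2,4-dimethoxyphenyl]acetate | CCOC(=O)Cc1c(OCc2ccccc2)cc(OC)c(CC=C)c1OC
F5 | step 10 | 2-[3-allyl-6-(benzyloxy)-2,4-dimethoxyphenyl]-1-[2,4,6-tris(benzyloxy)phenyl]ethan-1-one | O=C(Cc1c(OCc2ccccc2)cc(OC)c(CC=C)c1OC)c1c(OCc2ccccc2)cc(OCc2ccccc2)cc1OCc1ccccc1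
F6 | step 10 | 2-[3-allyl-6-(benzyloxy)-2,4-dimethoxyphenyl]-1-[2,4-bis(benzyloxy)-6-hydroxyphenyl]ethan-1-one | O=C(Cc1c(OCc2ccccc2)cc(OC)c(CC=C)c1OC)c1c(O)cc(OCc2ccccc2)cc1OCc1ccccc1
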